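# Proposed total synthesis of the bis(bibenzyl) macrocycle 27 (CNP0135015.0) through a chloroenone-masked ring D

## The problem

Target 27 is an 18-membered ring built from four benzene rings. Two CH2CH2 bridges (ring A–ring B and ring C–ring D) and two diaryl ether oxygens (ring B–O–ring C and ring A–O–ring D) hold it together. Ring B is para-linked and ring D meta-linked. Rings A and C are 1,2,4-trisubstituted, each with one free hydroxyl: para to the ether oxygen on ring A, ortho to it on ring C.

The molecule has no stereocentre, so nothing has to be controlled in the target. The only centre that appears on the way (C5 of the ring D precursor) directs nothing and is erased.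

The real difficulties are two. The first is closing a ring that contains four flat arenes, one of them a rigid para-phenylene. The second is the ring A–O–ring D ether: its oxygen sits next to the ortho bridge carbon of ring A, and ring D offers no activating group for a nucleophilic aromatic substitution.

Ring A is a hydroquinone monoaryl ether and ring C a catechol monoaryl ether. As free phenols both oxidise easily, so the two target hydroxyls are best carried as methyl ethers to the last step; the diaryl ethers themselves tolerate BBr3.

The enabling feature is the substitution of ring D. It carries only the bridge CH2 (C1) and the ether oxygen (C3), in a 1,3 relationship. These map onto C5 and C3 of a 5-substituted cyclohexane-1,3-dione, so the ether carbon can be the chlorine-bearing carbon of a 3-chlorocyclohex-2-enone. The price is one surplus oxygen on ring D (the enone carbonyl), which has to be removed after aromatisation.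

## Retrosynthesis

**27 to 26 and 25.** The two O–CH3 bonds are cut last (BBr3), so the oxidation-prone phenols of rings A and C exist only in the final compound. The ring D C–H of 26 is traced to the aryl triflate 25, and thus to a C–O bond. The forward step is a palladium-catalysed formate reduction that leaves diaryl and methyl ethers alone.

**25 to 24 to 20.** The triflate comes from phenol 24, whose hydroxyl is the former enone oxygen. Ring D of 24 is dearomatised by two hydrogens to the macrocyclic vinylogous aryl ester 20. The aryloxy group of 20 sits on an sp2 carbon and cannot be lost by β-elimination, so the forward reaction only has to remove H from C5 and C6. An α'-selenenylation followed by selenoxide syn-elimination does this; the resulting dienone is the keto tautomer of 24.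

**20 to 19 (key cut).** The bond cut is ring A oxygen to C3 of the cyclohexenone. The alternatives compare as follows:
- Cutting the ring B–O–ring C ether would need an activating group that the macrocycle does not have.
- Cutting a bibenzyl bridge would leave the hindered ring A–O–ring D ether to be made on an unactivated arene.
- The chosen cut puts the hardest bond into the ring closure and gives it an electrophile (a vinylogous acid chloride) that needs neither metal nor nitro group.

Precursor 19 is an open chain with one free phenol and a chloroenone. At the moment of closure ring D is a puckered half-chair and not a fourth flat arene. The forward reaction must favour intramolecular O-attack over oligomerisation.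

**19 to 18.** The C–Cl bond is traced to the enol oxygen of the achiral 1,3-dione 18, a vinylogous acid. The forward step must convert the dione and spare the free ring A phenol. Keeping the phenol free is preferred to protecting it, because any protecting group would later have to come off in the presence of the reactive chloroenone.

**18 to 13 and 14.** Ring D is opened at two C–C bonds: C5 to the malonate carbon (Michael) and C2 to the ester carbonyl (Claisen). This gives the (E)-enone 13 and diethyl malonate 14. It is the classical route to 5-substituted cyclohexane-1,3-diones and turns a ring into an acyclic chain. The forward sequence needs only alkoxide, hydroxide and acid, all tolerated by 13.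

**13 to 11 and 12, and 11 to 8 and 9.** The enone double bond is cut to aldehyde 11 and the stabilised ylide 12. The aryl–CH2 bond of the propanal is cut to aryl bromide 8 and allyl alcohol 9 (Heck arylation with redox isomerisation). This delivers the three-carbon chain in one step, where an aldehyde on ring C would need three.

**8 to 7 to 3 and 6.** The ring A–ring B bridge is traced through stilbene 7 to aldehyde 3 and phosphonium salt 6. The alkene must be saturated without loss of the ring C bromide, which calls for diimide and not hydrogenation over palladium. Salt 6 carries the ring A phenol unprotected; it comes in two steps from the commercial aldehyde 4 via alcohol 5.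

**3 to 1 and 2.** The ring B–O–ring C ether is cut to 5-bromo-2-methoxyphenol 1 and 4-fluorobenzaldehyde 2. The para-formyl group activates the fluoride for substitution. Bromophenol 1 is preferred to isovanillin because its bromide and the formyl group of ring B are different handles, so 3 needs no protecting group.

## Roads not taken

**Alternative 1:** Ring A would be built last, by Robinson annulation on the 18-membered α-aryloxy ketone A1. The α-carbon bearing the ring D oxygen adds to methyl vinyl ketone, and aldol condensation onto the ring ketone gives the macrocyclic 4-aryloxy-3-alkylcyclohex-2-enone A2. The cut removes two bonds of ring A (C3–C4 and C5=C6).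
- Merits: A1 has only three arenes and a flexible keto ether segment, and its ring A–O–ring D oxygen bond can be made by simple alkylation at sp3 carbon. The enone oxygen of A2 ends as the wanted ring A hydroxyl, so no deoxygenation is needed. In both respects this road is better than the chosen one.
- Weak points: A1 can enolise on either side, and the Michael adduct can close in two aldol directions. More seriously, A2 holds the aryloxy group on C4 of a cyclohexenone. Dienol formation followed by loss of the ring D phenoxide aromatises ring A without any oxidant and opens the macrocycle, whereas the desired aromatisation needs a two-electron oxidation that must outrun this elimination. A1 also needs its own macrocyclisation.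
- Comparison: the chosen plan answers the elimination problem with 20, where the aryloxy group is on an sp2 carbon and the hydrogens to be removed sit on carbons without a leaving group. It pays with two extra steps (triflation, reduction).

**Alternative 2:** Ring B would be formed by a macrocyclising Diels–Alder reaction of the open precursor A3. Its 2-aryloxybutadiene on the ring C oxygen and its ethynyl ketone on the ring A side would give the 1-acyl-4-aryloxycyclohexa-1,4-diene A4. The cut removes two C–C bonds of ring B.
- Merits: two C–C bonds and the macrocycle form in one step. The para relationship follows from the donor at C2 of the diene and the acceptor on the alkyne. The 1,4-diene is one mild oxidation from the arene, and ring B is not yet a rigid para-phenylene in the transition state. The endgame (aromatise, reduce the ketone to CH2, demethylate) is no longer than the chosen one.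
- Weak points: the 2-aryloxydiene is acid-labile, and the Lewis acid needed to accelerate the cycloaddition threatens it. The terminal ynone is a polymerisable Michael acceptor. In a tethered 18-membered transition state the tether, not the electronic preference, may decide the orientation, so the meta adduct is a real risk. The hindered ring A–O–ring D ether must still be made beforehand by a classical coupling.
- Comparison: the chosen plan closes the ring through a single O–C bond with no regiochemical choice, using a stable precursor and a bond-forming event of a known type. It concedes the better bond economy of A4.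

**Alternative 3:** The 17-membered quinol aryl ether dienone A5 would be treated with BF3·OEt2. The bridge CH2 would shift from the quaternary carbon to the neighbouring ring carbon, aromatising ring A and expanding the ring to the ring C methyl ether A6.
- Merits: the dienone is symmetric, so both ortho carbons give the same product. Aromatisation drives the expansion. A6 is one demethylation from 27, a clearly shorter endgame than the four steps after the key step of the chosen plan.
- Weak points: A5 requires an ether bond at a quaternary carbon inside a 17-membered ring, for which no reliable closure is apparent. Under Lewis acid the aryloxy group can leave as the ring D phenol, giving a phenoxonium ion or a para-quinone methide and an opened ring. A primary alkyl group also migrates poorly, so aryloxy shift to the ortho carbon would compete.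
- Comparison: the chosen plan is longer after the ring closure, but its key bond formation has a direct intermolecular counterpart and no competing heterolysis.

Key step: step 10

## Route

Assumption: 27 has no stereocentre and its macrocycle is taken to be conformationally mobile, so no descriptor is needed; 19 to 22 are racemic at C5 of the ring D precursor, 7 is an E/Z mixture, and 1, 9 and 12 are taken as catalogue compounds.

Step 1
Reactants: 1 5-bromo-2-methoxyphenol; 2 4-fluorobenzaldehyde
Product: 3 4-(5-bromo-2-methoxyphenoxy)benzaldehyde
Conditions: K2CO3, DMF, 130 °C
Reagents that add atoms: none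
Why: Nucleophilic aromatic substitution; the para-formyl group activates the fluoride toward the potassium phenoxide, and the aryl bromide is inert under these conditions.

Step 2
Reactants: 4 2-hydroxy-5-methoxybenzaldehyde
Product: 5 2-(hydroxymethyl)-4-methoxyphenol
Conditions: NaBH4, MeOH, 0 °C to rt
Reagents that add atoms: none
Why: Borohydride reduction of an aromatic aldehyde; a mild NH4Cl work-up avoids acid-induced quinone methide formation from the salicyl alcohol.

Step 3
Reactants: 5 2-(hydroxymethyl)-4-methoxyphenol
Product: 6 (2-hydroxy-5-methoxybenzyl)triphenylphosphonium bromide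
Conditions: PPh3·HBr, MeCN, reflux
Reagents that add atoms: triphenylphosphine hydrobromide, Br.P(c1ccccc1)(c1ccccc1)c1ccccc1
Why: Acid-promoted ionisation of the ortho-hydroxybenzyl alcohol and capture by triphenylphosphine, the standard direct route to 2-hydroxybenzylphosphonium salts; the salt should crystallise from the mixture.

Step 4
Reactants: 6 (2-hydroxy-5-methoxybenzyl)triphenylphosphonium bromide; 3 4-(5-bromo-2-methoxyphenoxy)benzaldehyde
Product: 7 2-{2-[4-(5-bromo-2-methoxyphenoxy)phenyl]ethenyl}-4-methoxyphenol (E/Z mixture)
Conditions: KOtBu (2.2 equiv), THF, 0 °C to rt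
Reagents that add atoms: none
Why: Wittig olefination; the first equivalent of base forms the phenoxide and the second the ylide, as is usual for unprotected 2-hydroxybenzylphosphonium salts, and the alkene geometry is irrelevant because the double bond is saturated in step 5.

Step 5
Reactants: 7 2-{2-[4-(5-bromo-2-methoxyphenoxy)phenyl]ethenyl}-4-methoxyphenol
Product: 8 2-{2-[4-(5-bromo-2-methoxyphenoxy)phenyl]ethyl}-4-methoxyphenol
Conditions: TsNHNH2, NaOAc, DME/H2O, reflux
Reagents that add atoms: none
Why: Diimide reduction; diimide generated in the flask transfers two hydrogens to the stilbene in a concerted syn fashion and does not touch the aryl bromide, which hydrogenation over palladium would endanger.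

Step 6
Reactants: 8 2-{2-[4-(5-bromo-2-methoxyphenoxy)phenyl]ethyl}-4-methoxyphenol; 9 allyl alcohol (prop-2-en-1-ol)
Product: 11 3-(3-{4-[2-(2-hydroxy-5-methoxyphenyl)ethyl]phenoxy}-4-methoxyphenyl)propanal, via prop-1-en-1-ol enol 10 (not isolated)
Conditions: Pd(OAc)2 (5 mol%), Bu4NCl, NaHCO3, DMF, 80 °C
Reagents that add atoms: none
Why: Heck arylation of allyl alcohol under phosphine-free phase-transfer conditions; after insertion at the terminal carbon, β-hydride elimination toward the carbinol carbon gives enol 10, which tautomerises to the 3-arylpropanal, and NaHCO3 is too weak to ionise the phenol to any extent.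

Step 7
Reactants: 11 3-(3-{4-[2-(2-hydroxy-5-methoxyphenyl)ethyl]phenoxy}-4-methoxyphenyl)propanal; 12 1-(triphenyl-λ5-phosphanylidene)propan-2-one
Product: 13 (E)-6-(3-{4-[2-(2-hydroxy-5-methoxyphenyl)ethyl]phenoxy}-4-methoxyphenyl)hex-3-en-2-one
Conditions: toluene, 80 °C
Reagents that add atoms: none
Why: Wittig reaction of a stabilised acyl ylide with an aliphatic aldehyde, which gives the (E)-enone under thermodynamic control of the oxaphosphetane pathway; the ylide is not basic enough to be quenched by the phenol.

Step 8
Reactants: 13 (E)-6-(3-{4-[2-(2-hydroxy-5-methoxyphenyl)ethyl]phenoxy}-4-methoxyphenyl)hex-3-en-2-one; 14 diethyl malonate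
Product: 18 5-[2-(3-{4-[2-(2-hydroxy-5-methoxyphenyl)ethyl]phenoxy}-4-methoxyphenyl)ethyl]cyclohexane-1,3-dione, via Michael adduct 15 (not isolated), via cyclic keto ester 16 (not isolated), via keto acid 17 (not isolated)
Conditions: NaOEt (3.5 equiv), EtOH, reflux; then aq. NaOH, reflux; then HCl, reflux
Reagents that add atoms: water, O (carboxyl oxygen of intermediate 17 only; none remains in 18)
Why: Michael–Claisen annulation as in the classical dimedone synthesis: sodiomalonate adds to the enone (15), the methyl ketone enolate closes onto an ester (16, driven by formation of the β-diketone enolate), and saponification with decarboxylation of the β-keto acid 17 gives the dione; the extra base covers the phenoxide, and 18 is achiral because its enol forms interconvert through the symmetric diketone.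

Step 9
Reactants: 18 5-[2-(3-{4-[2-(2-hydroxy-5-methoxyphenyl)ethyl]phenoxy}-4-methoxyphenyl)ethyl]cyclohexane-1,3-dione
Product: 19 3-chloro-5-[2-(3-{4-[2-(2-hydroxy-5-methoxyphenyl)ethyl]phenoxy}-4-methoxyphenyl)ethyl]cyclohex-2-en-1-one (racemic)
Conditions: (COCl)2 (1.1 equiv), DMF (cat.), CH2Cl2, 0 °C to rt
Reagents that add atoms: oxalyl chloride, ClC(=O)C(Cl)=O
Why: Conversion of a vinylogous acid into the vinylogous acid chloride by Vilsmeier-type activation of the enol oxygen and addition–elimination of chloride at C3; the enolised dione (pKa near 5) should react far faster than the phenol (pKa near 10), just as hydroxybenzoic acids give acid chlorides with the phenol intact, and the catalytic amount of DMF caps any O-formylation; C5 becomes a stereocentre with no bias, hence racemic.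

Step 10
Reactants: 19 3-chloro-5-[2-(3-{4-[2-(2-hydroxy-5-methoxyphenyl)ethyl]phenoxy}-4-methoxyphenyl)ethyl]cyclohex-2-en-1-one
Product: 20 macrocyclic vinylogous aryl ester (racemic): 18-membered ring in which the ring A oxygen is bonded to C3 of the 5-substituted cyclohex-2-en-1-one, with rings A and C as methyl ethers
Conditions: Cs2CO3 (3 equiv), DMF, 60 °C, slow addition of 19 to a final 2 mM
Reagents that add atoms: none
Why: Cs2CO3 ionises the ring A phenol, which is far more acidic than the CH2 groups flanking the enone. The phenoxide adds through oxygen to C3 of the 3-chlorocyclohex-2-enone, and the enolate expels chloride to give the vinylogous aryl ester (addition–elimination at a vinylogous acid chloride). The closest known reaction is the carbonate-mediated intermolecular coupling of phenols with 3-chlorocyclohex-2-enones to 3-aryloxycyclohexenones, used here intramolecularly. One ring closes, the 18-membered macrocycle, by an 18-exo-trig addition (the C2=C3 bond lies outside the forming ring) followed by loss of chloride. No stereocentre is created; C5 stays racemic and disappears in step 11. The step needs ring closure to beat oligomerisation, and O-attack to beat C-attack and enolisation; syringe-pump addition into dilute DMF keeps the stationary concentration low, the loosely paired caesium phenoxide reacts at oxygen, and carbonate is too weak to enolise the enone appreciably. The electrophilic carbon needs no activating group and tolerates the single ortho alkyl next to the ring A oxygen. The half-chair ring D precursor carries its side chain on an sp3 carbon, so the chain can fold across the ring with less strain than four flat arenes would impose.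

Step 11
Reactants: 20 macrocyclic vinylogous aryl ester
Product: 24 ring D phenol: macrocycle with aromatic ring D bearing a hydroxyl meta to both the bridge carbon and the ether oxygen, rings A and C as methyl ethers, via α'-phenylselanyl ketone 21 (not isolated), via selenoxide 22 (not isolated), via cyclohexa-2,5-dienone tautomer 23 (not isolated)
Conditions: LiN(iPr)2, THF, −78 °C; PhSeCl; then H2O2, pyridine, CH2Cl2, 0 °C to rt
Reagents that add atoms: benzeneselenenyl chloride, Cl[Se]c1ccccc1 (PhSe group of intermediates 21 and 22); hydrogen peroxide, OO (selenoxide oxygen of 22); none remains in 24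
Why: Selenoxide dehydrogenation: vinylogous esters are deprotonated kinetically at the α' carbon (C6), the enolate is selenenylated preferentially anti to the C5 chain, and oxidation gives selenoxide 22, which undergoes syn-elimination with the cis C5 hydrogen below room temperature; dienone 23 is the keto tautomer of the phenol and enolises at once, while pyridine buffers the selenenic acid.

Step 12
Reactants: 24 ring D phenol
Product: 25 ring D aryl triflate (trifluoromethanesulfonate of 24)
Conditions: Tf2O, pyridine, CH2Cl2, 0 °C
Reagents that add atoms: trifluoromethanesulfonic anhydride, O=S(=O)(OS(=O)(=O)C(F)(F)F)C(F)(F)F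
Why: O-Sulfonylation of the only free hydroxyl in the molecule; no other nucleophilic site is present.

Step 13
Reactants: 25 ring D aryl triflate
Product: 26 di-O-methyl ether of the target (methoxy on ring A and on ring C, ring D unsubstituted apart from bridge and ether)
Conditions: Pd(OAc)2, Ph2P(CH2)3PPh2, HCO2H, Et3N, DMF, 70 °C
Reagents that add atoms: none
Why: Palladium-catalysed formate reduction of an aryl triflate: zerovalent palladium inserts into the C–OTf bond, formate exchanges for triflate and loses CO2 to give an aryl palladium hydride, and reductive elimination forms the C–H bond; diaryl and methyl ethers do not undergo oxidative addition under these conditions.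

Step 14
Reactants: 26 di-O-methyl ether of the target
Product: 27 target macrocyclic bis(bibenzyl) diphenol (CNP0135015.0)
Conditions: BBr3, CH2Cl2, −78 °C to rt
Reagents that add atoms: none
Why: Lewis acid demethylation of aryl methyl ethers by bromide attack on the methyl carbon of the boron-complexed ether; diaryl ethers offer no carbon open to substitution and survive, and the free phenols appear only in this last step.

## Compound list

1 | 5-bromo-2-methoxyphenol | COc1ccc(Br)cc1O | starting material
2 | 4-fluorobenzaldehyde | O=Cc1ccc(F)cc1 | starting material
3 | 4-(5-bromo-2-methoxyphenoxy)benzaldehyde | COc1ccc(Br)cc1Oc1ccc(C=O)cc1 | intermediate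
4 | 2-hydroxy-5-methoxybenzaldehyde | COc1ccc(O)c(C=O)c1 | starting material
5 | 2-(hydroxymethyl)-4-methoxyphenol | COc1ccc(O)c(CO)c1 | intermediate
6 | (2-hydroxy-5-methoxybenzyl)triphenylphosphonium bromide | COc1ccc(O)c(C[P+](c2ccccc2)(c2ccccc2)c2ccccc2)c1.[Br-] | intermediate
7 | 2-{2-[4-(5-bromo-2-methoxyphenoxy)phenyl]ethenyl}-4-methoxyphenol (E/Z mixture) | COc1ccc(O)c(C=Cc2ccc(Oc3cc(Br)ccc3OC)cc2)c1 | intermediate
8 | 2-{2-[4-(5-bromo-2-methoxyphenoxy)phenyl]ethyl}-4-methoxyphenol | COc1ccc(O)c(CCc2ccc(Oc3cc(Br)ccc3OC)cc2)c1 | intermediate
9 | allyl alcohol (prop-2-en-1-ol) | C=CCO | starting material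
10 | 3-(3-{4-[2-(2-hydroxy-5-methoxyphenyl)ethyl]phenoxy}-4-methoxyphenyl)prop-1-en-1-ol (enol, E/Z unspecified) | COc1ccc(O)c(CCc2ccc(Oc3cc(CC=CO)ccc3OC)cc2)c1 | intermediate
11 | 3-(3-{4-[2-(2-hydroxy-5-methoxyphenyl)ethyl]phenoxy}-4-methoxyphenyl)propanal | COc1ccc(O)c(CCc2ccc(Oc3cc(CCC=O)ccc3OC)cc2)c1 | intermediate
12 | 1-(triphenyl-λ5-phosphanylidene)propan-2-one | CC(=O)C=P(c1ccccc1)(c1ccccc1)c1ccccc1 | starting material
13 | (E)-6-(3-{4-[2-(2-hydroxy-5-methoxyphenyl)ethyl]phenoxy}-4-methoxyphenyl)hex-3-en-2-one | COc1ccc(O)c(CCc2ccc(Oc3cc(CC/C=C/C(C)=O)ccc3OC)cc2)c1 | intermediate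
14 | diethyl malonate | CCOC(=O)CC(=O)OCC | starting material
15 | diethyl 2-[1-(3-{4-[2-(2-hydroxy-5-methoxyphenyl)ethyl]phenoxy}-4-methoxyphenyl)-5-oxohexan-3-yl]propanedioate (racemic Michael adduct) | COc1ccc(O)c(CCc2ccc(Oc3cc(CCC(CC(C)=O)C(C(=O)OCC)C(=O)OCC)ccc3OC)cc2)c1 | intermediate
16 | ethyl 6-[2-(3-{4-[2-(2-hydroxy-5-methoxyphenyl)ethyl]phenoxy}-4-methoxyphenyl)ethyl]-2,4-dioxocyclohexane-1-carboxylate (racemic, present as its sodium enolate) | COc1ccc(O)c(CCc2ccc(Oc3cc(CCC4CC(=O)CC(=O)C4C(=O)OCC)ccc3OC)cc2)c1 | intermediate
17 | 6-[2-(3-{4-[2-(2-hydroxy-5-methoxyphenyl)ethyl]phenoxy}-4-methoxyphenyl)ethyl]-2,4-dioxocyclohexane-1-carboxylic acid (racemic) | COc1ccc(O)c(CCc2ccc(Oc3cc(CCC4CC(=O)CC(=O)C4C(O)=O)ccc3OC)cc2)c1 | intermediate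
18 | 5-[2-(3-{4-[2-(2-hydroxy-5-methoxyphenyl)ethyl]phenoxy}-4-methoxyphenyl)ethyl]cyclohexane-1,3-dione | COc1ccc(O)c(CCc2ccc(Oc3cc(CCC4CC(=O)CC(=O)C4)ccc3OC)cc2)c1 | intermediate
19 | 3-chloro-5-[2-(3-{4-[2-(2-hydroxy-5-methoxyphenyl)ethyl]phenoxy}-4-methoxyphenyl)ethyl]cyclohex-2-en-1-one (racemic) | COc1ccc(O)c(CCc2ccc(Oc3cc(CCC4CC(Cl)=CC(=O)C4)ccc3OC)cc2)c1 | intermediate
20 | macrocyclic vinylogous aryl ester (racemic; ring A oxygen on C3 of the cyclohex-2-en-1-one) | COc1ccc2c(c1)CCc1ccc(cc1)Oc1cc(ccc1OC)CCC1CC(=CC(=O)C1)O2 | intermediate
21 | α'-phenylselanyl derivative of 20 (PhSe on C6 of the cyclohexenone, diastereomer mixture) | COc1ccc2c(c1)CCc1ccc(cc1)Oc1cc(ccc1OC)CCC1CC(=CC(=O)C1[Se]c1ccccc1)O2 | intermediate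
22 | selenoxide of 21 (diastereomer mixture) | COc1ccc2c(c1)CCc1ccc(cc1)Oc1cc(ccc1OC)CCC1CC(=CC(=O)C1[Se](=O)c1ccccc1)O2 | intermediate
23 | macrocyclic 3-aryloxy-5-alkylcyclohexa-2,5-dien-1-one (keto tautomer of 24) | COc1ccc2c(c1)CCc1ccc(cc1)Oc1cc(ccc1OC)CCC1=CC(=O)C=C(C1)O2 | intermediate
24 | ring D phenol (aromatic ring D with OH meta to bridge carbon and to ether oxygen; OMe on rings A and C) | COc1ccc2c(c1)CCc1ccc(cc1)Oc1cc(ccc1OC)CCc1cc(O)cc(c1)O2 | intermediate
25 | ring D aryl triflate | COc1ccc2c(c1)CCc1ccc(cc1)Oc1cc(ccc1OC)CCc1cc(OS(=O)(=O)C(F)(F)F)cc(c1)O2 | intermediate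
26 | di-O-methyl ether of the target | COc1ccc2c(c1)CCc1ccc(cc1)Oc1cc(ccc1OC)CCc1cccc(c1)O2 | intermediate
27 | target bis(bibenzyl) macrocycle, CNP0135015.0 | Oc1ccc2c(c1)CCc1ccc(cc1)Oc1cc(ccc1O)CCc1cccc(c1)O2 | target

## Step count and risks

Total: 14 steps. Longest linear sequence: 13 steps (4 through steps 2 and 3, then steps 4 to 14).

**Step 10 (key step).** The most likely failure is intermolecular substitution: cyclic dimers and oligomers form faster than the 18-membered ring because the chain contains the rigid para-linked ring B. Slow base-induced enolisation and self-condensation of the chloroenone during the long addition is a second risk.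

The fallback sets out from 3 (using 6, 9, 12 and 14 of the main route) and comes back at 20. It makes the same O–C3 bond intermolecularly and closes the ring elsewhere. The formyl group of 3 would be masked with ethylene glycol and TsOH as 2-[4-(5-bromo-2-methoxyphenoxy)phenyl]-1,3-dioxolane F1. The Heck reaction with 9, as in step 6, would give the propanal F2, and ylide 12 the enone F3. The malonate annulation of step 8, whose acidic decarboxylation also frees the aldehyde, would give the dione aldehyde F4, and oxalyl chloride the chloroenone aldehyde F5. The phenol of 6 would then be joined to F5 at normal concentration with one equivalent of K2CO3 in MeCN to give the phosphonium vinylogous ester F6. The macrocycle would be closed at the ring A–ring B bridge by a high-dilution intramolecular Wittig reaction (K2CO3, 18-crown-6, CH2Cl2) to the macrocyclic stilbene F7. Diimide reduction as in step 5 would deliver 20.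

**Step 9.** The risk is loss of chemoselectivity: acylation or formylation of the free ring A phenol by oxalyl chloride or the chloroiminium species, or premature intermolecular O–C coupling when the crude chloroenone is concentrated.

The fallback sets out from 18 and comes back at 19. The phenol would be silylated with TBSCl and imidazole (the labile silyl enol ether of the dione is lost on aqueous work-up) to give the silyl ether dione F8. Chlorination as in step 9 would give the silyl ether chloroenone F9. Acetic acid-buffered Bu4NF would then remove the silyl group while the phenol stays protonated, giving 19.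

**Step 11.** The syn-elimination fails if selenium enters cis to the C5 chain, which leaves no cis β-hydrogen. The electron-rich rings may also undergo electrophilic selenenylation, and the new phenol may be over-oxidised by peroxide-activated selenium species.

The fallback sets out from 20 and comes back at 24, replacing the selenium chemistry with a palladium enolate dehydrogenation (Saegusa–Ito oxidation). LiN(iPr)2 and Me3SiCl would give the cross-conjugated trimethylsilyl dienol ether F10. Pd(OAc)2 in MeCN would then form the oxa-π-allyl complex of divalent palladium, whose β-hydride elimination and tautomerisation give 24.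

**Step 6.** Oxidative addition to the electron-rich aryl bromide may be sluggish. Wrong-way β-hydride elimination would give cinnamyl alcohol, arylation at the internal carbon would give the branched aldehyde, and the product aldehyde may undergo aldol self-condensation in the warm basic medium.

The fallback sets out from 8 and comes back at 11. A Heck reaction with ethyl acrylate (Pd(OAc)2, P(o-tolyl)3, Et3N, DMF) would give the ethyl cinnamate F11. Hydrogenation over Pd/C (no bromide remains) would give the ethyl propanoate F12. Reduction with iBu2AlH at −78 °C, with one extra equivalent for the phenol, would give 11.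

## Further compounds

F1 | step 10 | 2-[4-(5-bromo-2-methoxyphenoxy)phenyl]-1,3-dioxolane | COc1ccc(Br)cc1Oc1ccc(cc1)C1OCCO1
F2 | step 10 | 3-{3-[4-(1,3-dioxolan-2-yl)phenoxy]-4-methoxyphenyl}propanal | COc1ccc(CCC=O)cc1Oc1ccc(cc1)C1OCCO1
F3 | step 10 | (E)-6-{3-[4-(1,3-dioxolan-2-yl)phenoxy]-4-methoxyphenyl}hex-3-en-2-one | COc1ccc(CC/C=C/C(C)=O)cc1Oc1ccc(cc1)C1OCCO1
F4 | step 10 | 4-{5-[2-(3,5-dioxocyclohexyl)ethyl]-2-methoxyphenoxy}benzaldehyde | COc1ccc(CCC2CC(=O)CC(=O)C2)cc1Oc1ccc(C=O)cc1
F5 | step 10 | 4-{5-[2-(3-chloro-5-oxocyclohex-3-en-1-yl)ethyl]-2-methoxyphenoxy}benzaldehyde (racemic) | COc1ccc(CCC2CC(Cl)=CC(=O)C2)cc1Oc1ccc(C=O)cc1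
F6 | step 10 | {2-[(5-{2-[3-(4-formylphenoxy)-4-methoxyphenyl]ethyl}-3-oxocyclohex-1-en-1-yl)oxy]-5-methoxybenzyl}triphenylphosphonium bromide (racemic) | COc1ccc(OC2=CC(=O)CC(CCc3ccc(OC)c(Oc4ccc(C=O)cc4)c3)C2)c(C[P+](c2ccccc2)(c2ccccc2)c2ccccc2)c1.[Br-]
F7 | step 10 | macrocyclic stilbene analogue of 20 (ring A–CH=CH–ring B, E/Z mixture, racemic) | COc1ccc2c(c1)C=Cc1ccc(cc1)Oc1cc(ccc1OC)CCC1CC(=CC(=O)C1)O2
F8 | step 9 | tert-butyldimethylsilyl ether of 18 at the ring A phenol | COc1ccc(O[Si](C)(C)C(C)(C)C)c(CCc2ccc(Oc3cc(CCC4CC(=O)CC(=O)C4)ccc3OC)cc2)c1
F9 | step 9 | tert-butyldimethylsilyl ether of 19 at the ring A phenol (racemic) | COc1ccc(O[Si](C)(C)C(C)(C)C)c(CCc2ccc(Oc3cc(CCC4CC(Cl)=CC(=O)C4)ccc3OC)cc2)c1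
F10 | step 11 | trimethylsilyl dienol ether of 20 (racemic) | COc1ccc2c(c1)CCc1ccc(cc1)Oc1cc(ccc1OC)CCC1CC(=CC(O[Si](C)(C)C)=C1)O2
F11 | step 6 | ethyl (E)-3-(3-{4-[2-(2-hydroxy-5-methoxyphenyl)ethyl]phenoxy}-4-methoxyphenyl)prop-2-enoate | COc1ccc(O)c(CCc2ccc(Oc3cc(/C=C/C(=O)OCC)ccc3OC)cc2)c1
F12 | step 6 | ethyl 3-(3-{4-[2-(2-hydroxy-5-methoxyphenyl)ethyl]phenoxy}-4-methoxyphenyl)propanoate | COc1ccc(O)c(CCc2ccc(Oc3cc(CCC(=O)OCC)ccc3OC)cc2)c1
A1 | alternative 1 | 18-membered macrocyclic α-aryloxy ketone | O=C1COc2cccc(c2)CCc2ccc(OC)c(c2)Oc2ccc(cc2)CC1
A2 | alternative 1 | macrocyclic 4-aryloxy-3-alkylcyclohex-2-enone (racemic) | O=C1C=C2C(CC1)Oc1cccc(c1)CCc1ccc(OC)c(c1)Oc1ccc(cc1)CC2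
A3 | alternative 2 | open precursor with 2-aryloxybuta-1,3-diene and ethynyl ketone | COc1ccc(Oc2cccc(CCc3ccc(OC)c(OC(=C)C=C)c3)c2)c(CC(=O)C#C)c1
A4 | alternative 2 | macrocyclic 1-acyl-4-aryloxycyclohexa-1,4-diene | COc1ccc2c(c1)CC(=O)C1=CCC(=CC1)Oc1cc(ccc1OC)CCc1cccc(c1)O2
A5 | alternative 3 | 17-membered quinol aryl ether dienone | O=C1C=CC2(C=C1)CCc1ccc(cc1)Oc1cc(ccc1OC)CCc1cccc(c1)O2
A6 | alternative 3 | ring C methyl ether of the target | Oc1ccc2c(c1)CCc1ccc(cc1)Oc1cc(ccc1OC)CCc1cccc(c1)O2
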